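## Analysis of the target

The target (21) is a depside: two benzene rings joined by one aryl ester, with no stereocentre and no further ring. Ring A carries OMe at C1, H at C2, methyl at C3, the ester carbonyl at C4, OH at C5 and CHO at C6. Ring B is fully substituted: ester oxygen at C1', methyl at C2', CO2H at C3', OH at C4', CHO at C5' and OH at C6'. The sensitive groups are two ortho-hydroxy aldehydes, a free 2,4-dihydroxybenzoic acid that decarboxylates easily in hot acid, and an aryl ester whose ring B oxygen has a free hydroxyl (C6') as neighbour, so base can shift the acyl group to that oxygen. The main difficulty is the ester itself. Its carbonyl is flanked by the C3 methyl and C5 hydroxyl, and its oxygen by the C2' methyl and C6' hydroxyl, so a direct esterification would join a di-ortho-substituted acid to a di-ortho-substituted phenol. In addition, four phenolic oxygens must be told apart (only the one at C1 is methylated) and two formyl groups placed. The route rests on the fact that ring A without its formyl group is an orsellinate: oxygen at C1 and C5, methyl at C3, carboxyl carbon on C4. That is the folding pattern of a linear 3,5,7-trioxooctanoyl chain, so the ester bond can be made while the acyl carbon is still an unhindered ketene carbon, and ring A closed afterwards across C3–C4.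

## Retrosynthetic reasoning

**21 ⇐ 20.** The last bond cut is the O–benzyl bond of the ring B carboxyl. The free acid is the least robust function, so it is unveiled last and under neutral conditions. A benzyl ester is preferred to an acid-labile ester because it survives both the acidic acetal cleavage and the Lewis-acid formylation that come before it. The forward step must cleave one benzylic C–O bond by hydrogenolysis without reducing two chelated aryl aldehydes.

**20 ⇐ 18.** Both aryl–CHO bonds (ring A C6, ring B C5') are cut together. Each lies ortho to a free phenol; ring B has no other free carbon and ring A has only C6 ortho to its one hydroxyl. A phenoxide-directed formylation can therefore place both carbons in one operation. Cutting here also keeps aldehydes out of the key step, where they would condense with the active methylene groups of the chain.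

**18 ⇐ 17 ⇐ 16.** The two methoxymethyl acetals of ring B and the methyl ether at ring A C1 are removed in thought. The order matters. In 16 the C5 hydroxyl is hydrogen-bonded to the ester carbonyl and the ring B oxygens are capped, so the C1 hydroxyl is the only phenol open to alkylation. The ring B phenols are released only afterwards (17 → 18), under acid, so that the acyl group is not induced to migrate.

**16 ⇐ 14 (key disconnection).** Ring A is opened at C3–C4. This leaves the linear 3,5,7-trioxooctanoate 14, in which chain C2 corresponds to ring A C4 and chain C7 to ring A C3. The gain is that the two ortho substituents of the benzoate do not yet exist in 14, whose ester is an ordinary β-keto ester. The forward reaction must make C2 attack C7 (through the aldol adduct 15) and must not let the aryloxy group leave.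

**14 ⇐ 5 + 12.** The ester C–O bond is cut to the phenol 12 and the acylketene 13, which is released from the dioxinone 5 by thermal cycloreversion. Adding an O–H bond across a ketene needs neither activating agent nor base, and the electrophilic carbon is sp-hybridised, so the crowding around the ring B oxygen is the only steric demand.

**5 ⇐ 3 + 4 and 3 ⇐ 1 + 2.** The chain is cut twice next to its ketones, back to the dioxinone 1 and two acetyl donors, the acid chloride 2 and the Weinreb amide 4. Two successive enolate C-acylations are the shortest way to the eight-carbon chain with the carboxyl end still masked.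

**12 ⇐ 9 ⇐ 8 ⇐ 7 ⇐ 6.** The C1'–O bond is traced back to a C–Br bond (through the aryllithium 10 and the borate 11). An electrophile attacks 8 at the carbon between the methyl group and an acetal oxygen, which is exactly C1', and the new hydroxyl is then the only free phenol of 12. Removing the acetals and the benzyl ester leads to 6, which already holds the methyl, carboxyl and two oxygens of ring B.

## Alternatives that were turned down

**Alternative 1:** Ring A is cut at C2–C3 and C1–C6, back to a 2-pyranone and a two-carbon ketene acetal. In the forward sense the ring B ester of 4-benzyloxy-6-methyl-2-oxo-2H-pyran-5-carboxylic acid, A1, would add 1,1-dimethoxyethene, A2, across pyranone C6 and C3. Decarboxylative cycloreversion and loss of one alkoxy group would give the aryl benzoate A3.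
- For: the C1 methoxy group comes from A2 and the C5 oxygen from the pyranone, so the two ring A oxygens are differentiated by construction. On this point it is stronger than the chosen route, which needs a selective methylation.
- Against: the ester in A1 must still be made at a carboxyl flanked by the pyranone C4 ether and C6 methyl, with a hindered ring B phenol, so the steric problem is moved and not removed. A pyranone with a donor at C4 and a methyl on the reacting C6 is a poor partner for A2 and would need forcing temperatures, which A2 tolerates badly. A3 carries four benzyl groups that leave together, exposing the free acid before either formyl group exists.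
- Comparison: A1 needs its own synthesis plus a hindered coupling, so no steps are saved. The chosen strategy offers in return an ester formed at an unhindered carbon and a ring closure with close precedent.

**Alternative 2:** Ring B is cut at C2'–C3' and C4'–C5' and taken below the aromatic oxidation level. The protected ring A acid A4 would be converted to its 4-oxopent-2-en-3-yl ester A5. Di-tert-butyl malonate, A6, would add to the β-carbon of A5, and the methyl ketone would then condense onto one malonate ester to give the cyclohexane-1,3-dione A7 as a diastereomer mixture.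
- For: ring A arrives complete, with its formyl group masked and its methyl ether in place, so no late regiochemical question arises on ring A. The 1,2,4-oxygenation of ring B comes from acyclic pieces without an aryl hydroxylation. Both points are stronger than in the chosen route.
- Against: A5 is an enol ester of an unsymmetrical 1,2-diketone, made by acylating an enolate with a hindered acyl donor, with regio- and geometry problems. Its β-carbon is methyl-substituted and deactivated by the α-acyloxy donor, and the enol ester can pass its acyl group to the malonate anion. In A7 the aroyloxy group sits α to a ketone beside an enolisable dione, which invites acyl shift or loss of the carboxylate. That loss aromatises the ring without the C1' oxygen and is redox-neutral, whereas the wanted aromatisation needs an oxidant.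
- Comparison: A7 is two steps (dehydrogenation, formylation) and several deprotections from the target, after a longer ring A synthesis. The chosen route reaches the aromatic level by a redox-neutral aldol–dehydration and builds ring B by four routine steps.

**Alternative 3:** Ring B is cut at C1'–C2' and C3'–C4'. The bis(trimethylsilyl) dienol ether A8, derived from the 4-acyloxyacetoacetate of the acid A4, would add to tert-butyl but-2-ynoate, A9. Loss of a silyl ether and enolisation would give the arene A10 with both ring B phenols free.
- For: the route is convergent, ring B appears aromatic and correctly oxygenated in one step, and ring A is complete. The hindered ester would be made by alkylating the carboxylate of A4 at a CH2 group, which avoids hindered acyl transfer as well as the ketene addition of the chosen route does.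
- Against: A9 is a singly activated alkyne with a methyl group on its β-carbon, a weak dienophile, and its union with A8 is intermolecular and needs heat that bis(silyl) dienes tolerate poorly. The acyloxy group sits on the nucleophilic terminus of A8, where it adds bulk and lowers reactivity, and generating A8 requires two enolisations next to a migratable acyl group. Ring B of A10 still lacks its formyl group, which would have to be added in the presence of an acetal, a methoxymethyl ether and a tert-butyl ester.
- Comparison: the step count is similar. The chosen key step is intramolecular and of a well-established type, so its single uncertainty (the aryl leaving group) is narrower than the reactivity question of A8 with A9.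

Key step: step 8

Remark: lithium enolates, phenoxides and other ionised forms of numbered compounds, and the tetrahedral or activated-acyl transients of acyl-transfer steps, carry no numbers of their own.
Remark: orsellinic acid 6 is taken as the commercial source of ring B; the polycarbonyl compounds 3, 5, 13, 14 and 15 are drawn as keto tautomers although they are largely enolised.

## Route

Step 1
Reactants: 1 2,2,6-trimethyl-4H-1,3-dioxin-4-one; 2 acetyl chloride
Product: 3 2,2-dimethyl-6-(2-oxopropyl)-4H-1,3-dioxin-4-one
Conditions: 1 (2 equiv), LiN(SiMe3)2 (2 equiv), THF, −78 °C; 2 (1 equiv), −78 → −20 °C; aq. NH4Cl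
Reagents that add atoms: none
Why: Kinetic deprotonation of the 6-methyl group gives the lithium dienolate, which is C-acylated at its γ-carbon by the acid chloride (Claisen-type acylation of a vinylogous ester enolate). The second equivalent of enolate takes up the more acidic proton of the product.

Step 2
Reactants: 3 2,2-dimethyl-6-(2-oxopropyl)-4H-1,3-dioxin-4-one; 4 N-methoxy-N-methylacetamide
Product: 5 6-(2,4-dioxopentyl)-2,2-dimethyl-4H-1,3-dioxin-4-one
Conditions: LiN(i-Pr)2 (2.5 equiv), THF, −78 °C; 4, −78 → −10 °C; aq. HCl to pH 3
Reagents that add atoms: none
Why: Double deprotonation gives a dianion whose terminal carbon (the former ketone methyl) is the more nucleophilic site. Acylation by the Weinreb amide stops at the chelated adduct, so no over-addition occurs (dianion Claisen condensation).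

Step 3
Reactants: 6 orsellinic acid (2,4-dihydroxy-6-methylbenzoic acid)
Product: 7 benzyl 2,4-dihydroxy-6-methylbenzoate
Conditions: BnBr (1.05 equiv), KHCO3, DMF, rt
Reagents that add atoms: benzyl bromide, BrCc1ccccc1
Why: Hydrogencarbonate ionises only the carboxylic acid, and SN2 O-alkylation of the carboxylate needs no attack at the hindered carboxyl carbon and no heating of the decarboxylation-prone acid.

Step 4
Reactants: 7 benzyl 2,4-dihydroxy-6-methylbenzoate
Product: 8 benzyl 2,4-bis(methoxymethoxy)-6-methylbenzoate
Conditions: NaH (2.4 equiv), MOMCl (2.4 equiv), DMF, 0 °C → rt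
Reagents that add atoms: chloromethyl methyl ether, COCCl
Why: Williamson-type alkylation of both sodium phenoxides; the strong base is needed to break the hydrogen bond between the ortho hydroxyl and the ester carbonyl.

Step 5
Reactants: 8 benzyl 2,4-bis(methoxymethoxy)-6-methylbenzoate
Product: 9 benzyl 3-bromo-4,6-bis(methoxymethoxy)-2-methylbenzoate
Conditions: NBS (1.05 equiv), MeCN, 0 °C → rt
Reagents that add atoms: N-bromosuccinimide, O=C1CCC(=O)N1Br
Why: Electrophilic aromatic bromination. The carbon para to one acetal oxygen and ortho to the other and to the methyl group is more reactive and less crowded than the carbon between the two acetal oxygens, as with orcinol dialkyl ethers.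

Step 6
Reactants: 9 benzyl 3-bromo-4,6-bis(methoxymethoxy)-2-methylbenzoate
Product: 12 benzyl 3-hydroxy-4,6-bis(methoxymethoxy)-2-methylbenzoate, via aryllithium 10 (not isolated), via lithium aryltriisopropoxyborate 11 (not isolated)
Conditions: B(Oi-Pr)3 (1.5 equiv), THF, −78 °C; n-BuLi (1.1 equiv), −78 → 0 °C; AcOH, 30% H2O2, 0 °C → rt
Reagents that add atoms: hydrogen peroxide, OO
Why: Bromine–lithium exchange at −78 °C is faster than addition to the doubly ortho-substituted benzyl ester, and the borate already present captures the aryllithium at once (in situ quench). Peroxide oxidation of the aryl–boron bond with 1,2-aryl shift then gives the phenol.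

Step 7
Reactants: 5 6-(2,4-dioxopentyl)-2,2-dimethyl-4H-1,3-dioxin-4-one; 12 benzyl 3-hydroxy-4,6-bis(methoxymethoxy)-2-methylbenzoate
Product: 14 3-(benzyloxycarbonyl)-4,6-bis(methoxymethoxy)-2-methylphenyl 3,5,7-trioxooctanoate, via acylketene 13 (not isolated)
Conditions: toluene, 110 °C, acetone distilled off; concentrated and used crude
Reagents that add atoms: none
Why: Thermal retro-[4+2] cleavage of the dioxinone releases the acylketene, whose sp carbon has no ortho substituents and is captured by the phenolic oxygen of 12 (known thermolysis–trapping of dioxinones by alcohols and phenols). No base or activating agent is present, so the acetals and the benzyl ester are untouched.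

Step 8
Reactants: 14 3-(benzyloxycarbonyl)-4,6-bis(methoxymethoxy)-2-methylphenyl 3,5,7-trioxooctanoate
Product: 16 3-(benzyloxycarbonyl)-4,6-bis(methoxymethoxy)-2-methylphenyl 2,4-dihydroxy-6-methylbenzoate, via aldol adduct 15 (not isolated)
Conditions: Et3N (2 equiv), CH2Cl2, 0 °C → rt; then AcOH (excess), rt
Reagents that add atoms: none
Why: This is a biomimetic aldol aromatisation, and the closest known reaction type is the mild-base cyclisation of alkyl 3,5,7-trioxoalkanoates, obtained by ketene trapping, to resorcylate esters. The amine deprotonates the chain; in the reacting tautomer the C3/C5 diketone is held as a hydrogen-bonded enolate, the terminal C7 methyl ketone is the free carbonyl and the ester α-carbon C2 is the nucleophilic terminus. C2 adds to C7 in a 6-(enolendo)-exo-trig closure, which forms ring A bond C3–C4 and gives the β-hydroxy ketone 15. Dehydration (completed by the acid) and two enolisations give the benzene ring; the two stereocentres of 15 vanish, so no stereocontrol is needed. The step needs chemoselectivity for the C2→C7 aldol over Claisen attack of C6 on the ester carbonyl, lactonisation by the C5 enol oxygen and E1cB release of a ketene, all of which would expel the ring B phenoxide. Three things should secure it: the ester carbonyl is shielded by the C2' methyl and C6' acetal of its aryl group, the medium holds no external nucleophile and only a weak amine buffered by its own ammonium salt, and aromatisation makes the aldol path irreversible. The ortho groups of the new benzoate (C3 methyl, C5 hydroxyl) appear only now, after the ester bond exists.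

Step 9
Reactants: 16 3-(benzyloxycarbonyl)-4,6-bis(methoxymethoxy)-2-methylphenyl 2,4-dihydroxy-6-methylbenzoate
Product: 17 3-(benzyloxycarbonyl)-4,6-bis(methoxymethoxy)-2-methylphenyl 2-hydroxy-4-methoxy-6-methylbenzoate
Conditions: MeI (1.1 equiv), K2CO3 (1.2 equiv), acetone, rt
Reagents that add atoms: iodomethane, CI
Why: Williamson methylation of the only non-chelated phenol (ring A C1), as in the selective 4-O-methylation of orsellinates. The C5 hydroxyl is held in a hydrogen bond to the ester carbonyl and the ring B oxygens are capped.

Step 10
Reactants: 17 3-(benzyloxycarbonyl)-4,6-bis(methoxymethoxy)-2-methylphenyl 2-hydroxy-4-methoxy-6-methylbenzoate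
Product: 18 benzyl 4,6-dihydroxy-3-[(2-hydroxy-4-methoxy-6-methylbenzoyl)oxy]-2-methylbenzoate
Conditions: HCl (3 M aq.), MeOH–THF, 40 °C
Reagents that add atoms: none
Why: Acid-catalysed acetal exchange removes both methoxymethyl groups, while the benzyl ester and the doubly ortho-substituted depside ester resist methanolysis. Acidic conditions avoid acyl migration to the newly freed neighbouring phenol.

Step 11
Reactants: 18 benzyl 4,6-dihydroxy-3-[(2-hydroxy-4-methoxy-6-methylbenzoyl)oxy]-2-methylbenzoate
Product: 20 benzyl 3-formyl-5-[(3-formyl-2-hydroxy-4-methoxy-6-methylbenzoyl)oxy]-2,4-dihydroxy-6-methylbenzoate, via bis(chloro ether) 19 (not isolated)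
Conditions: Cl2CHOMe (5 equiv), TiCl4 (6 equiv), CH2Cl2, −10 °C → rt; then 1 M HCl, 0 °C
Reagents that add atoms: dichloromethyl methyl ether, COC(Cl)Cl; water, O
Why: Twofold Rieche formylation: titanium phenoxides deliver the chloro(methoxy)methyl cation ortho to oxygen. Ring B has one free carbon (C5', between its hydroxyls) and ring A reacts at C6, ortho to its only hydroxyl. Each first formyl group deactivates its ring, and aqueous acid hydrolyses the α-chloro ethers to the aldehydes.

Step 12
Reactants: 20 benzyl 3-formyl-5-[(3-formyl-2-hydroxy-4-methoxy-6-methylbenzoyl)oxy]-2,4-dihydroxy-6-methylbenzoate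
Product: 21 3-formyl-5-[(3-formyl-2-hydroxy-4-methoxy-6-methylbenzoyl)oxy]-2,4-dihydroxy-6-methylbenzoic acid
Conditions: H2 (1 atm), 10% Pd/C, EtOAc, rt, stopped after uptake of 1 equiv
Reagents that add atoms: none
Why: Hydrogenolysis of the benzylic C–O bond of the ester under neutral conditions. The two aldehydes are chelated by ortho hydroxyls and conjugated to electron-rich rings, which slows their reduction enough to stop after ester cleavage, as is usual for formyl-bearing depside benzyl esters.

## Compound list

1 | 2,2,6-trimethyl-4H-1,3-dioxin-4-one | CC1=CC(=O)OC(C)(C)O1 | starting material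
2 | acetyl chloride | CC(Cl)=O | starting material
3 | 2,2-dimethyl-6-(2-oxopropyl)-4H-1,3-dioxin-4-one | CC(=O)CC1=CC(=O)OC(C)(C)O1 | intermediate
4 | N-methoxy-N-methylacetamide | CON(C)C(C)=O | starting material
5 | 6-(2,4-dioxopentyl)-2,2-dimethyl-4H-1,3-dioxin-4-one | CC(=O)CC(=O)CC1=CC(=O)OC(C)(C)O1 | intermediate
6 | orsellinic acid (2,4-dihydroxy-6-methylbenzoic acid) | Cc1cc(O)cc(O)c1C(=O)O | starting material
7 | benzyl 2,4-dihydroxy-6-methylbenzoate | Cc1cc(O)cc(O)c1C(=O)OCc1ccccc1 | intermediate
8 | benzyl 2,4-bis(methoxymethoxy)-6-methylbenzoate | COCOc1cc(C)c(C(=O)OCc2ccccc2)c(OCOC)c1 | intermediate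
9 | benzyl 3-bromo-4,6-bis(methoxymethoxy)-2-methylbenzoate | COCOc1cc(OCOC)c(C(=O)OCc2ccccc2)c(C)c1Br | intermediate
10 | benzyl 3-lithio-4,6-bis(methoxymethoxy)-2-methylbenzoate (aryllithium, not isolated) | COCOc1cc(OCOC)c(C(=O)OCc2ccccc2)c(C)c1[Li] | intermediate
11 | lithium {3-(benzyloxycarbonyl)-4,6-bis(methoxymethoxy)-2-methylphenyl}triisopropoxyborate (not isolated) | [Li+].COCOc1cc(OCOC)c(C(=O)OCc2ccccc2)c(C)c1[B-](OC(C)C)(OC(C)C)OC(C)C | intermediate
12 | benzyl 3-hydroxy-4,6-bis(methoxymethoxy)-2-methylbenzoate | COCOc1cc(OCOC)c(C(=O)OCc2ccccc2)c(C)c1O | intermediate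
13 | oct-1-ene-1,3,5,7-tetrone (acylketene, not isolated) | CC(=O)CC(=O)CC(=O)C=C=O | intermediate
14 | 3-(benzyloxycarbonyl)-4,6-bis(methoxymethoxy)-2-methylphenyl 3,5,7-trioxooctanoate | CC(=O)CC(=O)CC(=O)CC(=O)Oc1c(C)c(C(=O)OCc2ccccc2)c(OCOC)cc1OCOC | intermediate
15 | 3-(benzyloxycarbonyl)-4,6-bis(methoxymethoxy)-2-methylphenyl 2-hydroxy-2-methyl-4,6-dioxocyclohexane-1-carboxylate (aldol adduct, diastereomer mixture, not isolated) | CC1(O)CC(=O)CC(=O)C1C(=O)Oc1c(C)c(C(=O)OCc2ccccc2)c(OCOC)cc1OCOC | intermediate
16 | 3-(benzyloxycarbonyl)-4,6-bis(methoxymethoxy)-2-methylphenyl 2,4-dihydroxy-6-methylbenzoate | Cc1cc(O)cc(O)c1C(=O)Oc1c(C)c(C(=O)OCc2ccccc2)c(OCOC)cc1OCOC | intermediate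
17 | 3-(benzyloxycarbonyl)-4,6-bis(methoxymethoxy)-2-methylphenyl 2-hydroxy-4-methoxy-6-methylbenzoate | COc1cc(C)c(C(=O)Oc2c(C)c(C(=O)OCc3ccccc3)c(OCOC)cc2OCOC)c(O)c1 | intermediate
18 | benzyl 4,6-dihydroxy-3-[(2-hydroxy-4-methoxy-6-methylbenzoyl)oxy]-2-methylbenzoate | COc1cc(C)c(C(=O)Oc2c(C)c(C(=O)OCc3ccccc3)c(O)cc2O)c(O)c1 | intermediate
19 | benzyl 3-[chloro(methoxy)methyl]-5-({3-[chloro(methoxy)methyl]-2-hydroxy-4-methoxy-6-methylbenzoyl}oxy)-2,4-dihydroxy-6-methylbenzoate (stereoisomer mixture, not isolated) | COc1cc(C)c(C(=O)Oc2c(C)c(C(=O)OCc3ccccc3)c(O)c(C(Cl)OC)c2O)c(O)c1C(Cl)OC | intermediate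
20 | benzyl 3-formyl-5-[(3-formyl-2-hydroxy-4-methoxy-6-methylbenzoyl)oxy]-2,4-dihydroxy-6-methylbenzoate | COc1cc(C)c(C(=O)Oc2c(C)c(C(=O)OCc3ccccc3)c(O)c(C=O)c2O)c(O)c1C=O | intermediate
21 | 3-formyl-5-[(3-formyl-2-hydroxy-4-methoxy-6-methylbenzoyl)oxy]-2,4-dihydroxy-6-methylbenzoic acid | COc1cc(C)c(C(=O)Oc2c(C)c(C(=O)O)c(O)c(C=O)c2O)c(O)c1C=O | target

## Step count and least certain steps

Total step count: 12. Longest linear sequence: 10 steps (6 → 21, steps 3 to 12). The dioxinone branch (steps 1 and 2) joins at step 7.

**Step 8 (key step).** The most likely failure is expulsion of the ring B phenoxide, by lactonisation through the C5 enol oxygen, by Claisen closure from C6 or by E1cB fragmentation, because an aryloxide leaves more easily than the alkoxides on which this cyclisation is established. Slow dehydration of 15 under conditions mild enough for the acetals is a second weakness. The fallback reverses the order of ring formation and acylation, and sets out from 5 and 12. Compound 5 is aromatised with Et3N in CH2Cl2, where the acyl carbon is locked in the dioxinone and cannot be lost, to 7-hydroxy-2,2,5-trimethyl-4H-1,3-benzodioxin-4-one F1. MeI and K2CO3 methylate its single phenol to 7-methoxy-2,2,5-trimethyl-4H-1,3-benzodioxin-4-one F2. Irradiation of F2 near 300 nm in CH2Cl2 in the presence of 12 releases acetone and the quinoketene 3-methoxy-5-methyl-6-(oxomethylidene)cyclohexa-2,4-dien-1-one F3, which adds 12 at its ketene carbon (known photochemical acylation by benzodioxinones). This gives 17 directly, where the route is rejoined.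

**Step 7.** The acylketene 13 may be captured by its own C5 enol oxygen, or may dimerise, faster than the hindered phenol 12 adds, and the crude triketo ester may begin to cyclise unselectively in hot toluene. The fallback gives up the ketene for the classical depside esterification and sets out from 12. Commercial methyl 2,4-dihydroxy-6-methylbenzoate F4 is methylated at its non-chelated hydroxyl (MeI, K2CO3, acetone) to methyl 2-hydroxy-4-methoxy-6-methylbenzoate F5. Saponification (KOH, aq. DMSO, 80 °C, cold acidification) gives 2-hydroxy-4-methoxy-6-methylbenzoic acid F6. F6 is coupled with 12 by N,N'-dicyclohexylcarbodiimide in toluene to give 17, where the route is rejoined. This hindered acylation is expected to be slow, which is why it is only the fallback.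

**Step 11.** Ring A may be formylated at the wrong carbon (C2, para to the hydroxyl), the second formylation may stay incomplete, or the Lewis acid may cleave the chelated benzyl ester or promote acyl migration on ring B. The fallback formylates the rings one at a time by two different mechanisms and sets out from 17. MgCl2, Et3N and paraformaldehyde in MeCN at reflux (magnesium phenoxide-directed ortho-hydroxymethylation followed by hydride transfer) formylate only ring A, since ring B has no free phenol, and give 3-(benzyloxycarbonyl)-4,6-bis(methoxymethoxy)-2-methylphenyl 3-formyl-2-hydroxy-4-methoxy-6-methylbenzoate F7. HCl in MeOH–THF removes the acetals to give benzyl 3-[(3-formyl-2-hydroxy-4-methoxy-6-methylbenzoyl)oxy]-4,6-dihydroxy-2-methylbenzoate F8. Cl2CHOMe and TiCl4 then attack only the single free carbon of ring B, ring A being deactivated by its aldehyde, through benzyl 3-[chloro(methoxy)methyl]-5-[(3-formyl-2-hydroxy-4-methoxy-6-methylbenzoyl)oxy]-2,4-dihydroxy-6-methylbenzoate F9. Hydrolysis on work-up gives 20, where the route is rejoined.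

**Step 6.** n-BuLi or the aryllithium may add to the benzyl ester, or the hindered aryllithium may be protonated before borylation, which returns 8. The fallback replaces the organolithium by a palladium-catalysed borylation and sets out from 9. B2pin2, Pd(OAc)2, SPhos and KOAc in dioxane at 90 °C give benzyl 4,6-bis(methoxymethoxy)-2-methyl-3-(4,4,5,5-tetramethyl-1,3,2-dioxaborolan-2-yl)benzoate F10. Oxidation with NaBO3·4H2O in THF–water gives 12, where the route is rejoined.

**Step 12.** One or both aryl aldehydes may be over-reduced in competition with cleavage of the benzyl ester. The fallback is a non-reductive dealkylation that sets out from 20. Me3SiI, generated from Me3SiCl and NaI in MeCN at 0 °C, silylates the ester, and iodide attacks the benzylic carbon in an SN2 step that is much faster than cleavage of the aryl methyl ether at this temperature. Aqueous work-up hydrolyses the silyl ester and silyl ethers and gives 21 directly; no new compound is made.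

## Further compounds

F1 | step 8 | 7-hydroxy-2,2,5-trimethyl-4H-1,3-benzodioxin-4-one | Cc1cc(O)cc2OC(C)(C)OC(=O)c12
F2 | step 8 | 7-methoxy-2,2,5-trimethyl-4H-1,3-benzodioxin-4-one | COc1cc(C)c2C(=O)OC(C)(C)Oc2c1
F3 | step 8 | 3-methoxy-5-methyl-6-(oxomethylidene)cyclohexa-2,4-dien-1-one | COC1=CC(=O)C(=C=O)C(C)=C1
F4 | step 7 | methyl 2,4-dihydroxy-6-methylbenzoate | COC(=O)c1c(C)cc(O)cc1O
F5 | step 7 | methyl 2-hydroxy-4-methoxy-6-methylbenzoate | COC(=O)c1c(C)cc(OC)cc1O
F6 | step 7 | 2-hydroxy-4-methoxy-6-methylbenzoic acid | COc1cc(C)c(C(=O)O)c(O)c1
F7 | step 11 | 3-(benzyloxycarbonyl)-4,6-bis(methoxymethoxy)-2-methylphenyl 3-formyl-2-hydroxy-4-methoxy-6-methylbenzoate | COc1cc(C)c(C(=O)Oc2c(C)c(C(=O)OCc3ccccc3)c(OCOC)cc2OCOC)c(O)c1C=O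
F8 | step 11 | benzyl 3-[(3-formyl-2-hydroxy-4-methoxy-6-methylbenzoyl)oxy]-4,6-dihydroxy-2-methylbenzoate | COc1cc(C)c(C(=O)Oc2c(C)c(C(=O)OCc3ccccc3)c(O)cc2O)c(O)c1C=O
F9 | step 11 | benzyl 3-[chloro(methoxy)methyl]-5-[(3-formyl-2-hydroxy-4-methoxy-6-methylbenzoyl)oxy]-2,4-dihydroxy-6-methylbenzoate | COc1cc(C)c(C(=O)Oc2c(C)c(C(=O)OCc3ccccc3)c(O)c(C(Cl)OC)c2O)c(O)c1C=O
F10 | step 6 | benzyl 4,6-bis(methoxymethoxy)-2-methyl-3-(4,4,5,5-tetramethyl-1,3,2-dioxaborolan-2-yl)benzoate | COCOc1cc(OCOC)c(C(=O)OCc2ccccc2)c(C)c1B1OC(C)(C)C(C)(C)O1
F0 | step 12 | none | none
A1 | alternative 1 | 3-(benzyloxycarbonyl)-4,6-bis(benzyloxy)-2-methylphenyl 4-(benzyloxy)-6-methyl-2-oxo-2H-pyran-5-carboxylate | Cc1oc(=O)cc(OCc2ccccc2)c1C(=O)Oc1c(C)c(C(=O)OCc2ccccc2)c(OCc2ccccc2)cc1OCc1ccccc1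
A2 | alternative 1 | 1,1-dimethoxyethene | C=C(OC)OC
A3 | alternative 1 | 3-(benzyloxycarbonyl)-4,6-bis(benzyloxy)-2-methylphenyl 2-(benzyloxy)-4-methoxy-6-methylbenzoate | COc1cc(C)c(C(=O)Oc2c(C)c(C(=O)OCc3ccccc3)c(OCc3ccccc3)cc2OCc2ccccc2)c(OCc2ccccc2)c1
A4 | alternative 2 | 3-(1,3-dioxolan-2-yl)-4-methoxy-2-(methoxymethoxy)-6-methylbenzoic acid | COCOc1c(C2OCCO2)c(OC)cc(C)c1C(=O)O
A5 | alternative 2 | 4-oxopent-2-en-3-yl 3-(1,3-dioxolan-2-yl)-4-methoxy-2-(methoxymethoxy)-6-methylbenzoate | CC=C(OC(=O)c1c(C)cc(OC)c(C2OCCO2)c1OCOC)C(C)=O
A6 | alternative 2 | di-tert-butyl malonate | CC(C)(C)OC(=O)CC(=O)OC(C)(C)C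
A7 | alternative 2 | tert-butyl 5-{[3-(1,3-dioxolan-2-yl)-4-methoxy-2-(methoxymethoxy)-6-methylbenzoyl]oxy}-6-methyl-2,4-dioxocyclohexane-1-carboxylate (diastereomer mixture) | COCOc1c(C3OCCO3)c(OC)cc(C)c1C(=O)OC2C(C)C(C(=O)OC(C)(C)C)C(=O)CC2=O
A8 | alternative 3 | 4-methoxy-2,4-bis(trimethylsilyloxy)buta-1,3-dien-1-yl 3-(1,3-dioxolan-2-yl)-4-methoxy-2-(methoxymethoxy)-6-methylbenzoate | COC(O[Si](C)(C)C)=CC(O[Si](C)(C)C)=COC(=O)c1c(C)cc(OC)c(C2OCCO2)c1OCOC
A9 | alternative 3 | tert-butyl but-2-ynoate | CC#CC(=O)OC(C)(C)C
A10 | alternative 3 | tert-butyl 3-{[3-(1,3-dioxolan-2-yl)-4-methoxy-2-(methoxymethoxy)-6-methylbenzoyl]oxy}-4,6-dihydroxy-2-methylbenzoate | COCOc1c(C3OCCO3)c(OC)cc(C)c1C(=O)Oc2c(C)c(C(=O)OC(C)(C)C)c(O)cc2O
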